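L, charged alone, passes into E and onward, and three flasks differing only in their charge are read for cE at the same time.

common to all: time 5.0 h

| run | L |
|---|---|
| Sunday's | 0.0050 M |
| Friday's | 0.0080 M |
| Monday's | 0.012 M |

    L ⇌ Q (K1 = 0.0129, k1 = 6.90 × 10⁻⁵ s⁻¹)
    L + E → L.E (k2 = 0.0117 M⁻¹ s⁻¹)
    E → Z (k3 = 1.77 × 10⁻⁵ s⁻¹)
    Q → X (k4 = 1.28 × 10⁻⁴ s⁻¹)
    L → E (k5 = 1.32 × 10⁻⁴ s⁻¹)
    E ⇌ X (K6 = 12.3, k6 = 8.35 × 10⁻⁵ s⁻¹)

- percent here means L units held: one L.E counts as two
- "hardly changes" means that all values lie within two and a half points (for a concentration: within two and a half percent of the largest)
- run time (Sunday's): 5.0 h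

1. [E] at the end for Sunday's, Friday's, Monday's, in this order
2. the shape of the row from first to last (rises all the way / rises, then falls / falls, then rises / hardly changes / falls all the way)

Follow one molecule of L. At its first fork, the route through Q to X runs at 1.25% of the rate of the passing of L into E, so the molecule is counted as becoming E. E leaves for X and Z at 0.364 h⁻¹ in sum, while L feeds E at 0.475 h⁻¹; the way back from X, whose rate constant is 12.3 times smaller than the forward one, is set aside in this reckoning. This first-order chain puts E at 29.5% of the charge at 5.0 h, a share the charge does not enter.

The charge enters at the next fork, where L acts on E as a pseudo-first-order trap. On Sunday's, 0.443 is the capture number, the rate constant of L + E times the charged cL over the rate constant of L into E: the captures expected of an E molecule that sees all of L decay. It is 0.709 on Friday's and 1.06 on Monday's. A typical E is taken as born at the half-life reckoned from the rate constant of L into E, 1.46 h, with half of L still ahead, so its chance of escape is estimated as exp(−N/2): 0.801 on Sunday's, 0.589 on Monday's. From Sunday's to Monday's the charge grows 2.40 times, more than the escape chance shrinks, so the row rises: 0.00118 M, 0.00166 M, 0.00208 M.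

The forecast, lower than this reckoning on the first two points, gave 0.00113 M, 0.0016 M, 0.00208 M, rises all the way, and its grounds were that the L + E step “grows with concentration and pulls that fraction down”.

The flasks gave 0.00121 M, 0.00171 M, 0.00223 M, rises all the way. On Sunday's, the passing of L into E had 45% of its turnover up to 5.0 h behind it after 1.00 h, and the passing of L + E into L.E had 74% of its own behind it after 2.50 h, with L then at 26.2% of the charge. At 5.00 h on Sunday's, the forward passing of E into X ran 21 times faster than capture. Sunday's cE stood at 0.820 of the chain's figure, with capture number 0.443; Monday's, with 1.06, stood at 0.630, and L.E held 34.4% of Monday's charged L at 5.00 h, each L.E counted as two L.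

(The rate constants were set for the occasion; what happens was integrated by code.)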